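**Retrosynthetic overview**

1. The tetrahydrofuran of target 15 (ring atoms O, C9, C8, C8', C7') is disconnected last as a formal (3+2) of an epoxide C–C–O unit (C8, C9, O) with an alkene (C8'=C7'). Bonds C8–C8' and C7'–O are made in one operation from the open biaryl 13, which carries an (S)-oxiranylmethyl arm on ring A and an (E)-prop-1-enyl arm on ring B.
2. Enabling feature: C8–C8' belongs to both the eight-membered carbocycle and the tetrahydrofuran, C9–O sits exo on C8, and C7' is a benzylic carbon para to a methoxy group of ring B with its methyl-bearing neighbour C8' trans to the aryl group. Opening an epoxide at C8 by the β-carbon of an (E)-propenylarene therefore closes the carbocycle first and leaves an alkoxide and a benzylic cation placed to close the tetrahydrofuran.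
3. 13 comes from Suzuki–Miyaura coupling of bromo epoxide 12 (from 5-bromo-1,2,3-trimethoxybenzene and (S)-epichlorohydrin, the only source of chirality) with boronate 6 (from 2-bromo-3,4,5-trimethoxybenzaldehyde).
4. Order of ring formation: both arenes are bought; oxirane (temporary ring, step 6); biaryl bond (step 7); eight-membered carbocycle and then, last, the tetrahydrofuran (both in step 8). No protecting groups are used.

Key step: step 8

Assumption: the target structure carries no descriptor for the biaryl axis, so its sense is taken to be the one that the oxygen bridge allows; lignan locants are used (ring A with C7, C8, C9; ring B with C7', C8', and C9' as the methyl carbon).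

**Route**

Step 1
Reactants: 1 2-bromo-3,4,5-trimethoxybenzaldehyde; 2 ethylmagnesium bromide
Product: 3 1-(2-bromo-3,4,5-trimethoxyphenyl)propan-1-ol (racemic)
Conditions: EtMgBr (1.2 equiv), THF, −20 → 0 °C; then H2O
Reagents that add atoms: none
Why: Grignard addition to an aryl aldehyde, which is faster than magnesium–bromine exchange at this temperature; the new carbinol centre is racemic and is removed in step 2.

Step 2
Reactants: 3 1-(2-bromo-3,4,5-trimethoxyphenyl)propan-1-ol
Product: 4 2-bromo-3,4,5-trimethoxy-1-[(E)-prop-1-enyl]benzene
Conditions: TsOH·H2O (5 mol %), toluene, reflux, Dean–Stark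
Reagents that add atoms: none
Why: acid-catalysed E1 dehydration of a benzylic alcohol gives the conjugated propenylarene under thermodynamic control, hence the (E)-alkene, as in the classical preparation of asarone-type propenylbenzenes.

Step 3
Reactants: 4 2-bromo-3,4,5-trimethoxy-1-[(E)-prop-1-enyl]benzene
Product: 6 2-{2,3,4-trimethoxy-6-[(E)-prop-1-enyl]phenyl}-4,4,5,5-tetramethyl-1,3,2-dioxaborolane, via aryllithium 5 (not isolated)
Conditions: n-BuLi (1.05 equiv), THF, −78 °C; iPrOBpin, −78 °C → rt; then H2O
Reagents that add atoms: 2-isopropoxy-4,4,5,5-tetramethyl-1,3,2-dioxaborolane, CC(C)OB1OC(C)(C)C(C)(C)O1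
Why: bromine–lithium exchange followed by borylation of the aryllithium; exchange at −78 °C outruns addition of n-BuLi to the styrene, and the alkene geometry is not touched.

Step 4
Reactants: 7 5-bromo-1,2,3-trimethoxybenzene; 8 (S)-epichlorohydrin [(S)-2-(chloromethyl)oxirane]
Product: 10 (2S)-1-chloro-3-(3,4,5-trimethoxyphenyl)propan-2-ol, via Grignard reagent 9 (not isolated)
Conditions: Mg, THF, reflux; then CuI (10 mol %), 8, THF, −40 → 0 °C; then H2O
Reagents that add atoms: none
Why: copper-catalysed opening of epichlorohydrin by an aryl Grignard reagent at the unsubstituted oxirane carbon and not at the C–Cl bond (the two paths would end in opposite enantiomers of 12); the stereocentre is not a reacting centre and stays (S).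

Step 5
Reactants: 10 (2S)-1-chloro-3-(3,4,5-trimethoxyphenyl)propan-2-ol
Product: 11 (2S)-1-(2-bromo-3,4,5-trimethoxyphenyl)-3-chloropropan-2-ol
Conditions: NBS (1.05 equiv), MeCN, 0 °C → rt
Reagents that add atoms: N-bromosuccinimide, O=C1CCC(=O)N1Br
Why: electrophilic aromatic bromination; the two free ring positions are equivalent and each is ortho and para to a methoxy group, so one monobromide should form while the alcohol and the alkyl chloride are left alone.

Step 6
Reactants: 11 (2S)-1-(2-bromo-3,4,5-trimethoxyphenyl)-3-chloropropan-2-ol
Product: 12 (2S)-2-[(2-bromo-3,4,5-trimethoxyphenyl)methyl]oxirane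
Conditions: NaOH (2 M aq), THF, 0 °C → rt
Reagents that add atoms: none
Why: intramolecular Williamson etherification of the chlorohydrin (3-exo-tet displacement at the CH2Cl carbon); the stereocentre is not attacked and keeps its configuration.

Step 7
Reactants: 12 (2S)-2-[(2-bromo-3,4,5-trimethoxyphenyl)methyl]oxirane; 6 2-{2,3,4-trimethoxy-6-[(E)-prop-1-enyl]phenyl}-4,4,5,5-tetramethyl-1,3,2-dioxaborolane
Product: 13 4,4',5,5',6,6'-hexamethoxy-2-[(2S)-oxiran-2-ylmethyl]-2'-[(E)-prop-1-enyl]-1,1'-biphenyl (the atropisomer matched with the C8 centre)
Conditions: Pd(OAc)2 (5 mol %), SPhos (10 mol %), K3PO4, toluene/H2O (10:1), 90 °C; atropisomers separated (SiO2), the unwanted one re-equilibrated (Ph2O, 200 °C) and separated again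
Reagents that add atoms: none
Why: Suzuki–Miyaura coupling with a ligand made for tetra-ortho-substituted, electron-rich biaryls; the stereogenic axis forms without control, so 13 arises as two atropisomers, and the one whose two arms can meet in step 8 (identified by a trial of that step) is carried on.

Step 8
Reactants: 13 4,4',5,5',6,6'-hexamethoxy-2-[(2S)-oxiran-2-ylmethyl]-2'-[(E)-prop-1-enyl]-1,1'-biphenyl
Product: 15 (7'S,8S,8'S)-7',9-epoxy-3,3',4,4',5,5'-hexamethoxy-2,2'-cyclolignane (the target), via ring-opened zwitterion 14 (not isolated)
Conditions: BF3·OEt2 (1.1 equiv), CH2Cl2 (0.002 M), −78 → −40 °C; then Et3N, aq. NaHCO3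
Reagents that add atoms: none
Why: Proposed new method: BF3 activates the oxirane, and the β-carbon of the (E)-propenyl group on ring B (an isoelemicin-type styrene, the strongest π-nucleophile present) opens it at the internal carbon C8 from the back side, which closes the eight-membered carbocycle (exo with respect to the epoxide, endo with respect to the alkene) and leaves zwitterion 14, a C7' benzylic cation para to a methoxy group beside a C9 alkoxide; collapse of this ion pair by C–O bond formation then closes the five-membered tetrahydrofuran as the last ring. The closest known reaction types are the Lewis-acid epoxy-arene and epoxy-olefin cyclisations of terminal epoxides, which open in the exo mode at the internal carbon with inversion and can end by capture of the cation by the epoxide oxygen, and the formal (3+2) cycloaddition of epoxides with styrenes by C–O cleavage; new here are the eight-membered ring and the non-benzylic epoxide carbon. C8 is set by inversion at the (S)-epoxide carbon, C8' by the (E)-geometry of the alkene because carbon and oxygen are delivered to the same face (methyl trans to the aryl group and to the ring A CH2), and C7' has no freedom, since the O–CH2 bridge can span C8 and C7' on one face of the new carbocycle only, which also fixes the sense of the biaryl axis. The step needs internal and not terminal opening of the epoxide, and C-alkylation before any hydride shift: the first is secured by ring size (eight- against nine-membered) and by the greater cation character of the secondary carbon, the second by the proximity that the biaryl imposes on the two ortho arms and by the low temperature. It also needs direct attack to outrun participation by ring A, which is plausible because the para-methoxy group of ring A is twisted out of conjugation by its two neighbours. High dilution keeps the styrene from intermolecular alkylation, and only the atropisomer of 13 in which the two arms can meet in this way is used.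

**Compound list**

1 | 2-bromo-3,4,5-trimethoxybenzaldehyde | O=Cc1cc(OC)c(OC)c(OC)c1Br | starting material
2 | ethylmagnesium bromide | CC[Mg]Br | starting material
3 | 1-(2-bromo-3,4,5-trimethoxyphenyl)propan-1-ol (racemic) | CCC(O)c1cc(OC)c(OC)c(OC)c1Br | intermediate
4 | 2-bromo-3,4,5-trimethoxy-1-[(E)-prop-1-enyl]benzene | C/C=C/c1cc(OC)c(OC)c(OC)c1Br | intermediate
5 | {2,3,4-trimethoxy-6-[(E)-prop-1-enyl]phenyl}lithium | C/C=C/c1cc(OC)c(OC)c(OC)c1[Li] | intermediate
6 | 2-{2,3,4-trimethoxy-6-[(E)-prop-1-enyl]phenyl}-4,4,5,5-tetramethyl-1,3,2-dioxaborolane | C/C=C/c1cc(OC)c(OC)c(OC)c1B1OC(C)(C)C(C)(C)O1 | intermediate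
7 | 5-bromo-1,2,3-trimethoxybenzene | COc1cc(Br)cc(OC)c1OC | starting material
8 | (S)-epichlorohydrin | ClC[C@@H]1CO1 | starting material
9 | (3,4,5-trimethoxyphenyl)magnesium bromide | COc1cc([Mg]Br)cc(OC)c1OC | intermediate
10 | (2S)-1-chloro-3-(3,4,5-trimethoxyphenyl)propan-2-ol | COc1cc(C[C@H](O)CCl)cc(OC)c1OC | intermediate
11 | (2S)-1-(2-bromo-3,4,5-trimethoxyphenyl)-3-chloropropan-2-ol | COc1cc(C[C@H](O)CCl)c(Br)c(OC)c1OC | intermediate
12 | (2S)-2-[(2-bromo-3,4,5-trimethoxyphenyl)methyl]oxirane | COc1cc(C[C@H]2CO2)c(Br)c(OC)c1OC | intermediate
13 | 4,4',5,5',6,6'-hexamethoxy-2-[(2S)-oxiran-2-ylmethyl]-2'-[(E)-prop-1-enyl]-1,1'-biphenyl (matched atropisomer) | COc1cc(C[C@H]2CO2)c(c(OC)c1OC)-c1c(/C=C/C)cc(OC)c(OC)c1OC | intermediate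
14 | ring-opened zwitterion: eight-membered carbocycle closed, benzylic cation at C7', alkoxide at C9 (held by BF3 in the flask), C8 and C8' as in 15 | COc1cc2c(c(OC)c1OC)-c1c(cc(OC)c(OC)c1OC)[CH+][C@@H](C)[C@H](C2)C[O-] | intermediate
15 | (7'S,8S,8'S)-7',9-epoxy-3,3',4,4',5,5'-hexamethoxy-2,2'-cyclolignane: hexamethoxy-dibenzocyclooctadiene with an O–CH2 bridge from C7' to C8 and a methyl group on C8' trans to both ring neighbours in the tetrahydrofuran | COc1cc2c(c(OC)c1OC)-c1c(cc(OC)c(OC)c1OC)[C@H]1OC[C@@H](C2)[C@@H]1C | target

**Step count**

Total steps: 8. Longest linear sequence: 5 steps (steps 4, 5, 6, 7, 8; the branch through steps 1, 2, 3, 7, 8 is equally long).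

**Steps most likely to fail**

1. Step 8 (Proposed new method). What may go wrong: the activated epoxide may open at its terminal carbon (nine-membered ring), or a hydride shift to the aldehyde may occur before the alkene arrives. Aryl participation by ring A could erode the inversion at C8, and the zwitterion could lose a proton instead of closing the ring. The fallback uses known reaction types; it sets out from 13 and comes back at 15. Cp2TiCl (trivalent titanium, made in the flask from Cp2TiCl2 and zinc dust; THF, slow addition of 13) opens the epoxide reductively to the secondary C8 radical with the oxygen held on C9 (Nugent–RajanBabu opening). The radical adds 8-endo to the β-carbon of the styrene, and the benzylic radical is reduced by a second Cp2TiCl and protonated on work-up. This should give the dibenzocyclooctadiene alcohol F1 (hydroxymethyl on C8, methyl on C8', CH2 at C7'). A hypoiodite δ-C–H etherification (PhI(OAc)2, I2, visible light, cyclohexane/CH2Cl2) then closes the tetrahydrofuran as the last ring: the C9 alkoxy radical abstracts the benzylic hydrogen at C7' through a six-membered transition state (1,5-hydrogen transfer), and the benzylic radical is oxidised and captured by the hydroxyl group to give 15. Because the C8 radical is planar, the configuration at C8 and C8' would here be relayed from the axis of the single atropisomer of 13 and not from the epoxide carbon, and a C8' epimer may have to be removed at the stage of F1.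

2. Step 7. What may go wrong: transmetalation between two di-ortho-substituted partners may be slow, so that protodeboronation of 6 becomes the faster process, and the epoxide may be opened hydrolytically in hot aqueous base. The fallback sets out from 4 and comes back at 13, and does without boron, base and water. Aryllithium 5, made from 4 as in step 3, is transmetalated with ZnCl2 (THF, −78 °C → rt) to the arylzinc chloride F2. This is coupled with 12 in a Negishi reaction (Pd2(dba)3, RuPhos, THF, 60 °C), which organozinc reagents allow in the presence of an epoxide. The pair of atropisomers is then handled as in step 7.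

3. Step 2. What may go wrong: acid-catalysed dimerisation of the electron-rich propenylarene through its benzylic cation, and incomplete (E)-selectivity. The fallback sets out from 1 and comes back at 4, and avoids both carbinol 3 and any cation. Wittig ethylidenation of 1 (EtPPh3Br, KOtBu, THF, 0 °C) gives the alkene as a mixture of 4 and its (Z)-isomer F3. Catalytic PdCl2(MeCN)2 (divalent palladium, CH2Cl2, rt) then isomerises the mixture to the thermodynamically favoured (E)-alkene 4.

**Further compounds**

F1 | step 8 | hexamethoxy-dibenzocyclooctadiene alcohol: hydroxymethyl on C8, methyl on C8', CH2 at C7', C8 and C8' as in 15 | COc1cc2c(c(OC)c1OC)-c1c(cc(OC)c(OC)c1OC)C[C@@H](C)[C@H](C2)CO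
F2 | step 7 | chlorido{2,3,4-trimethoxy-6-[(E)-prop-1-enyl]phenyl}zinc | C/C=C/c1cc(OC)c(OC)c(OC)c1[Zn]Cl
F3 | step 2 | 2-bromo-3,4,5-trimethoxy-1-[(Z)-prop-1-enyl]benzene | C/C=C\c1cc(OC)c(OC)c(OC)c1Br
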